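**Plan** (locants are those of the azulene skeleton of the target)

- Retrosynthesis: the C4–O ester bond is cut last; the ring bonds C4–C5 and C3a–C8a are then cut together, which opens both rings to an acyclic bis(silyl enol ether) with a methallyl ketone end.
- Enabling feature: C8a (α to the C8 ketone) and C3a (α to C4, an aldehyde carbon in the open chain) are two enol-type donor carbons of a 1,4-dioxygenated C8–C8a–C3a–C4 array whose central bond is shared by the five- and seven-membered rings. The β-methyl enone C6=C7–C8=O is the footprint of a methallyl group whose CH2 terminus (C5) can close the seven-membered ring onto C4.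
- The chain is (S)-terpinen-4-ol opened by ozonolysis (ten of the fifteen skeletal carbons, the tertiary carbinol and the future angular methyl), plus one Wittig carbon (C8) and a methallyl Grignard reagent (C5–C7 and the ring methyl).
- Forward order: ring opening, one-carbon homologation to the ester, TIPS enol ether at the aldehyde end, ester enolate–ketene–Grignard tandem to the regiodefined ketone enol silane, then the oxidative cascade (cyclopentane first through C3a–C8a, cycloheptenone second through C4–C5), desilylation, acylation.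
- Stereochemistry: C3 comes unchanged from (S)-terpinen-4-ol; C3a, C8a and C4 are set under its control in the key step.

Key step: step 8

Assumption: (S)-(+)-terpinen-4-ol is used in enantioenriched commercial form, so the enantiomeric purity of the route is that of this starting material.

**Step 1**
Reactants: 1 (S)-terpinen-4-ol; 2 triethylsilyl trifluoromethanesulfonate
Product: 3 triethyl{[(1S)-4-methyl-1-(propan-2-yl)cyclohex-3-en-1-yl]oxy}silane
Conditions: Et3SiOTf, 2,6-lutidine, CH2Cl2, 0 °C to rt
Reagents that add atoms: triethylsilyl trifluoromethanesulfonate (2), CC[Si](CC)(CC)OS(=O)(=O)C(F)(F)F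
Why: Silylation of a hindered tertiary alcohol with a silyl triflate and 2,6-lutidine is a standard protection, and the carbinol stereocentre (the future C3) is not involved.

**Step 2**
Reactants: 3 triethyl{[(1S)-4-methyl-1-(propan-2-yl)cyclohex-3-en-1-yl]oxy}silane; 4 ozone; 5 trimethyl orthoformate
Product: 8 (5S)-7,7-dimethoxy-5-(propan-2-yl)-5-[(triethylsilyl)oxy]heptan-2-one, via ozonide 6 (not isolated), via keto aldehyde 7 (not isolated)
Conditions: O3, CH2Cl2, −78 °C; PPh3, −78 °C to rt; then HC(OMe)3, MeOH, PPTS (cat.), 0 °C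
Reagents that add atoms: ozone (4), [O-][O+]=O; trimethyl orthoformate (5), COC(OC)OC
Why: Ozonolysis of the single trisubstituted C=C bond with phosphine reduction of the ozonide gives the keto aldehyde, and acid-catalysed acetalisation with an orthoformate at 0 °C is chemoselective for the aldehyde over the methyl ketone, which masks the aldehyde terminus for the next two steps.

**Step 3**
Reactants: 8 (5S)-7,7-dimethoxy-5-(propan-2-yl)-5-[(triethylsilyl)oxy]heptan-2-one; 9 (methoxymethyl)triphenylphosphonium chloride
Product: 10 triethyl{[(3S)-1,1,7-trimethoxy-6-methyl-3-(propan-2-yl)hept-6-en-3-yl]oxy}silane (E/Z mixture)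
Conditions: [Ph3PCH2OMe]Cl, KOtBu, THF, 0 °C to rt
Reagents that add atoms: (methoxymethyl)triphenylphosphonium chloride (9), COC[P+](c1ccccc1)(c1ccccc1)c1ccccc1.[Cl-]
Why: Wittig methoxymethylenation of the methyl ketone adds the one carbon that becomes the ring ketone carbon, and the E/Z mixture of enol ethers converges in the next step.

**Step 4**
Reactants: 10 triethyl{[(3S)-1,1,7-trimethoxy-6-methyl-3-(propan-2-yl)hept-6-en-3-yl]oxy}silane; 11 pyridinium chlorochromate
Product: 12 methyl (5S)-7,7-dimethoxy-2-methyl-5-(propan-2-yl)-5-[(triethylsilyl)oxy]heptanoate (both C2 epimers)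
Conditions: [C5H5NH][CrO3Cl], NaOAc, 4 Å MS, CH2Cl2, rt
Reagents that add atoms: pyridinium chlorochromate (11), [O-][Cr](=O)(=O)Cl.c1cc[nH+]cc1
Why: Chlorochromate oxidation of an enol ether to the ester is a known one-step alternative to hydrolysis plus aldehyde oxidation, buffered here to spare the acetal and the silyl ether; the α-methyl stereocentre forms as a mixture and is made planar again in step 7.

**Step 5**
Reactants: 12 methyl (5S)-7,7-dimethoxy-2-methyl-5-(propan-2-yl)-5-[(triethylsilyl)oxy]heptanoate; 13 water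
Product: 14 methyl (5S)-2-methyl-7-oxo-5-(propan-2-yl)-5-[(triethylsilyl)oxy]heptanoate (both C2 epimers)
Conditions: PPTS (cat.), acetone–H2O, 40 °C
Reagents that add atoms: water (13), O
Why: Mild acid-catalysed acetal hydrolysis frees the aldehyde while the hindered tertiary silyl ether and the ester persist.

**Step 6**
Reactants: 14 methyl (5S)-2-methyl-7-oxo-5-(propan-2-yl)-5-[(triethylsilyl)oxy]heptanoate; 15 tri(propan-2-yl)silyl trifluoromethanesulfonate
Product: 16 methyl (5R,6E)-2-methyl-5-(propan-2-yl)-5-[(triethylsilyl)oxy]-7-{[tri(propan-2-yl)silyl]oxy}hept-6-enoate (both C2 epimers)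
Conditions: iPr3SiOTf, Et3N, CH2Cl2, −78 °C to 0 °C
Reagents that add atoms: tri(propan-2-yl)silyl trifluoromethanesulfonate (15), CC(C)[Si](C(C)C)(C(C)C)OS(=O)(=O)C(F)(F)F
Why: Soft enolisation of the aldehyde with a silyl triflate and Et3N gives the silyl enol ether with the ester inert, and the E isomer is expected because the silyloxy group avoids the fully substituted neighbouring carbon (the descriptor changes from S to R only through the priority change, not through inversion).

**Step 7**
Reactants: 16 methyl (5R,6E)-2-methyl-5-(propan-2-yl)-5-[(triethylsilyl)oxy]-7-{[tri(propan-2-yl)silyl]oxy}hept-6-enoate; 17 (2-methylprop-2-en-1-yl)magnesium chloride; 18 chlorotrimethylsilane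
Product: 22 (8R,9E)-2,5-dimethyl-8-(propan-2-yl)-8-[(triethylsilyl)oxy]-4-[(trimethylsilyl)oxy]-10-{[tri(propan-2-yl)silyl]oxy}deca-1,4,9-triene, via lithium ester enolate 19 (not isolated), via ketene 20 (not isolated), via chloromagnesium enolate 21 (not isolated)
Conditions: LiN(iPr)2, THF, −78 °C; CH2=C(CH3)CH2MgCl, −78 °C to rt; then Me3SiCl, DMPU, −78 °C to 0 °C; non-aqueous work-up
Reagents that add atoms: (2-methylprop-2-en-1-yl)magnesium chloride (17), C=C(C)C[Mg]Cl; chlorotrimethylsilane (18), C[Si](C)(C)Cl
Why: In this ester enolate–ketene–Grignard tandem the α,α-disubstituted ester enolate expels methoxide on warming, the allylic Grignard reagent adds to the ketene carbonyl carbon to give the ketone enolate with its double bond fixed toward the methyl-bearing carbon, and O-silylation traps this regiochemistry, which deprotonation of the β,γ-unsaturated ketone could not give.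

**Step 8**
Reactants: 22 (8R,9E)-2,5-dimethyl-8-(propan-2-yl)-8-[(triethylsilyl)oxy]-4-[(trimethylsilyl)oxy]-10-{[tri(propan-2-yl)silyl]oxy}deca-1,4,9-triene
Product: 24 (3R,3aS,4S,8aS)-6,8a-dimethyl-3-(propan-2-yl)-3-[(triethylsilyl)oxy]-4-{[tri(propan-2-yl)silyl]oxy}-2,3,3a,4,5,8a-hexahydroazulen-8(1H)-one, via cyclopentane keto aldehyde 23 (not isolated)
Conditions: Cu(OTf)2 (2.3 equiv), Cu2O (2 equiv), MeCN–CH2Cl2, −30 °C to 0 °C
Reagents that add atoms: none
Why: Proposed new method: one-electron oxidation of the tetrasubstituted trimethylsilyl enol ether by divalent copper gives a radical cation whose carbon terminus adds to the β-carbon of the tethered TIPS enol ether (5-exo-trig, closing the cyclopentane and joining two enol-type donor carbons), a second oxidation turns the α-silyloxy radical into a TIPS-oxocarbenium ion (equivalent to keto aldehyde 23 plus iPr3SiOTf), and the isopropenyl terminus of the methallyl ketone attacks it in Markovnikov fashion (7-endo-trig Prins closure of the cycloheptane), after which the tertiary cation loses the proton α to the ketone to give the conjugated enone with the silyl group left on oxygen. The closest known reaction types are the oxidative cyclisation of unsaturated silyl enol ethers with Cu(OTf)2/Cu2O including cation-terminated tandem versions, the oxidative coupling of bis(silyl enol ethers) to 1,4-dicarbonyl compounds, and Lewis-acid-promoted carbonyl-ene (Prins) closures of methallyl-bearing aldehydes to seven-membered rings; their merger in one flask is what is new. The ring-fusion CH is controlled by the adjacent carbinol stereocentre, which should place its silyloxy group in the plane of the (E)-enol ether and its isopropyl group anti to the incoming carbon, so that the new hydrogen ends up cis to isopropyl. The quaternary carbon is set in the same transition state, where the bulky oxygen-bearing arm should point away from the TIPSO–CH= terminus and the methyl group sit over it, which places the ketone arm and the formyl carbon trans on the cyclopentane and hence gives the trans ring fusion. The silyloxy-bearing carbon is set in the Prins closure through a chair-like seven-membered transition state with the (E)-oxocarbenium substituent pseudo-equatorial, that is, with its hydrogen anti to the ring-fusion hydrogen. The step needs chemoselective oxidation of the more electron-rich tetrasubstituted enol ether (secured by its substitution), no closure of the radical cation onto the isopropenyl group (that would be a disfavoured 5-endo mode), and ring closure faster than loss of the silyl group, which the non-nucleophilic triflate medium buffered by Cu2O is meant to secure.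

**Step 9**
Reactants: 24 (3R,3aS,4S,8aS)-6,8a-dimethyl-3-(propan-2-yl)-3-[(triethylsilyl)oxy]-4-{[tri(propan-2-yl)silyl]oxy}-2,3,3a,4,5,8a-hexahydroazulen-8(1H)-one
Product: 25 (3R,3aS,4S,8aS)-3,4-dihydroxy-6,8a-dimethyl-3-(propan-2-yl)-2,3,3a,4,5,8a-hexahydroazulen-8(1H)-one
Conditions: HF·pyridine, pyridine, THF, 0 °C to rt
Reagents that add atoms: none
Why: Fluoride-driven cleavage of both Si–O bonds (silyl ether deprotection) under buffered, non-basic conditions avoids the retro-aldol and elimination pathways open to the δ-hydroxy enone under base.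

**Step 10**
Reactants: 25 (3R,3aS,4S,8aS)-3,4-dihydroxy-6,8a-dimethyl-3-(propan-2-yl)-2,3,3a,4,5,8a-hexahydroazulen-8(1H)-one; 26 3,4,5-trimethoxybenzoyl chloride
Product: 27 (3R,3aS,4S,8aS)-3-hydroxy-6,8a-dimethyl-8-oxo-3-(propan-2-yl)-1,2,3,3a,4,5,8,8a-octahydroazulen-4-yl 3,4,5-trimethoxybenzoate
Conditions: 3,4,5-(MeO)3C6H2COCl, Et3N, DMAP (cat.), CH2Cl2, 0 °C to rt
Reagents that add atoms: 3,4,5-trimethoxybenzoyl chloride (26), COc1cc(C(=O)Cl)cc(OC)c1OC
Why: DMAP-catalysed acylation (nucleophilic catalysis) with the acid chloride selects the secondary C4 hydroxyl over the hindered tertiary one and leaves all stereocentres untouched.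

**Compound list**

1 | (S)-(+)-terpinen-4-ol, (1S)-4-methyl-1-(propan-2-yl)cyclohex-3-en-1-ol | CC1=CC[C@](O)(C(C)C)CC1 | starting material
2 | triethylsilyl trifluoromethanesulfonate | CC[Si](CC)(CC)OS(=O)(=O)C(F)(F)F | starting material
3 | triethyl{[(1S)-4-methyl-1-(propan-2-yl)cyclohex-3-en-1-yl]oxy}silane | CC1=CC[C@](O[Si](CC)(CC)CC)(C(C)C)CC1 | intermediate
4 | ozone | [O-][O+]=O | starting material
5 | trimethyl orthoformate | COC(OC)OC | starting material
6 | ozonide of 3, triethyl{[(4S)-1-methyl-4-(propan-2-yl)-7,8,9-trioxabicyclo[4.2.1]nonan-4-yl]oxy}silane (bridgehead configuration not defined) | CC12CC[C@@](O[Si](CC)(CC)CC)(C(C)C)CC(OO1)O2 | intermediate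
7 | (3S)-6-oxo-3-(propan-2-yl)-3-[(triethylsilyl)oxy]heptanal | CC(=O)CC[C@@](O[Si](CC)(CC)CC)(C(C)C)CC=O | intermediate
8 | (5S)-7,7-dimethoxy-5-(propan-2-yl)-5-[(triethylsilyl)oxy]heptan-2-one | CC(=O)CC[C@@](O[Si](CC)(CC)CC)(C(C)C)CC(OC)OC | intermediate
9 | (methoxymethyl)triphenylphosphonium chloride | COC[P+](c1ccccc1)(c1ccccc1)c1ccccc1.[Cl-] | starting material
10 | triethyl{[(3S)-1,1,7-trimethoxy-6-methyl-3-(propan-2-yl)hept-6-en-3-yl]oxy}silane (E/Z mixture) | COC=C(C)CC[C@@](O[Si](CC)(CC)CC)(C(C)C)CC(OC)OC | intermediate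
11 | pyridinium chlorochromate | [O-][Cr](=O)(=O)Cl.c1cc[nH+]cc1 | starting material
12 | methyl (5S)-7,7-dimethoxy-2-methyl-5-(propan-2-yl)-5-[(triethylsilyl)oxy]heptanoate (both C2 epimers) | COC(=O)C(C)CC[C@@](O[Si](CC)(CC)CC)(C(C)C)CC(OC)OC | intermediate
13 | water | O | starting material
14 | methyl (5S)-2-methyl-7-oxo-5-(propan-2-yl)-5-[(triethylsilyl)oxy]heptanoate (both C2 epimers) | COC(=O)C(C)CC[C@@](O[Si](CC)(CC)CC)(C(C)C)CC=O | intermediate
15 | tri(propan-2-yl)silyl trifluoromethanesulfonate | CC(C)[Si](C(C)C)(C(C)C)OS(=O)(=O)C(F)(F)F | starting material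
16 | methyl (5R,6E)-2-methyl-5-(propan-2-yl)-5-[(triethylsilyl)oxy]-7-{[tri(propan-2-yl)silyl]oxy}hept-6-enoate (both C2 epimers) | COC(=O)C(C)CC[C@@](O[Si](CC)(CC)CC)(C(C)C)/C=C/O[Si](C(C)C)(C(C)C)C(C)C | intermediate
17 | (2-methylprop-2-en-1-yl)magnesium chloride | C=C(C)C[Mg]Cl | starting material
18 | chlorotrimethylsilane | C[Si](C)(C)Cl | starting material
19 | lithium enolate of 16 | COC(O[Li])=C(C)CC[C@@](O[Si](CC)(CC)CC)(C(C)C)/C=C/O[Si](C(C)C)(C(C)C)C(C)C | intermediate
20 | ketene, (5R,6E)-2-methyl-5-(propan-2-yl)-5-[(triethylsilyl)oxy]-7-{[tri(propan-2-yl)silyl]oxy}hepta-1,6-dien-1-one | O=C=C(C)CC[C@@](O[Si](CC)(CC)CC)(C(C)C)/C=C/O[Si](C(C)C)(C(C)C)C(C)C | intermediate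
21 | chloromagnesium enolate (C4=C5) of (8R,9E)-2,5-dimethyl-8-(propan-2-yl)-8-[(triethylsilyl)oxy]-10-{[tri(propan-2-yl)silyl]oxy}deca-1,9-dien-4-one | C=C(C)CC(O[Mg]Cl)=C(C)CC[C@@](O[Si](CC)(CC)CC)(C(C)C)/C=C/O[Si](C(C)C)(C(C)C)C(C)C | intermediate
22 | (8R,9E)-2,5-dimethyl-8-(propan-2-yl)-8-[(triethylsilyl)oxy]-4-[(trimethylsilyl)oxy]-10-{[tri(propan-2-yl)silyl]oxy}deca-1,4,9-triene (geometry at C4=C5 not defined) | C=C(C)CC(O[Si](C)(C)C)=C(C)CC[C@@](O[Si](CC)(CC)CC)(C(C)C)/C=C/O[Si](C(C)C)(C(C)C)C(C)C | intermediate
23 | (1R,2S,5R)-2-methyl-2-(3-methylbut-3-enoyl)-5-(propan-2-yl)-5-[(triethylsilyl)oxy]cyclopentane-1-carbaldehyde | C=C(C)CC(=O)[C@@]1(C)CC[C@@](O[Si](CC)(CC)CC)(C(C)C)[C@@H]1C=O | intermediate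
24 | (3R,3aS,4S,8aS)-6,8a-dimethyl-3-(propan-2-yl)-3-[(triethylsilyl)oxy]-4-{[tri(propan-2-yl)silyl]oxy}-2,3,3a,4,5,8a-hexahydroazulen-8(1H)-one | CC(C)[Si](C(C)C)(C(C)C)O[C@H]1CC(C)=CC(=O)[C@@]2(C)CC[C@@](O[Si](CC)(CC)CC)(C(C)C)[C@H]12 | intermediate
25 | (3R,3aS,4S,8aS)-3,4-dihydroxy-6,8a-dimethyl-3-(propan-2-yl)-2,3,3a,4,5,8a-hexahydroazulen-8(1H)-one | O[C@H]1CC(C)=CC(=O)[C@@]2(C)CC[C@@](O)(C(C)C)[C@H]12 | intermediate
26 | 3,4,5-trimethoxybenzoyl chloride | COc1cc(C(=O)Cl)cc(OC)c1OC | starting material
27 | (3R,3aS,4S,8aS)-3-hydroxy-6,8a-dimethyl-8-oxo-3-(propan-2-yl)-1,2,3,3a,4,5,8,8a-octahydroazulen-4-yl 3,4,5-trimethoxybenzoate (CNP0218356.1) | COc1cc(C(=O)O[C@H]2CC(C)=CC(=O)[C@@]3(C)CC[C@@](O)(C(C)C)[C@H]23)cc(OC)c1OC | target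

**Step count and risks**

Total steps: 10. Longest linear sequence: 10 steps, from 1.

Steps most likely to fail:

Step 8 (proposed new method). What may go wrong: the silyl group may leave the C4 oxocarbenium ion, or the ion may be intercepted, before the seven-membered ring closes; the Lewis acidic medium may ionise the allylic tertiary silyl ether of 22; facial selectivity at the quaternary carbon in the first bond formation may be poor (literature on 1-substituted hexenyl radicals does not settle which group ends up cis to the formyl carbon). Fallback with known chemistry, setting out from 22: the two enol silanes are coupled alone with (NH4)2Ce(NO3)6 and NaHCO3 in MeCN at −30 °C (oxidative coupling of a bis(silyl enol ether) to a 1,4-dicarbonyl compound). The keto aldehyde 23 is now isolated, which allows separation of isomers at the quaternary carbon and equilibration of the formyl-bearing carbon with DBU. Me2AlCl in CH2Cl2 at −78 °C then closes the seven-membered ring by an intramolecular carbonyl-ene (Prins) reaction to (3R,3aS,4S,8aS)-4-hydroxy-6,8a-dimethyl-3-(propan-2-yl)-3-[(triethylsilyl)oxy]-2,3,3a,4,5,8a-hexahydroazulen-8(1H)-one F1, and HF·pyridine removes the triethylsilyl group to give 25, where the route is rejoined.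

Step 7. What may go wrong: Claisen-type self-condensation of the ester enolate, or attack of the Grignard reagent on unfragmented ester, instead of clean fragmentation to the ketene; incomplete O-silylation of the magnesium enolate. Fallback, setting out from 16: KOSiMe3 in THF cleaves the methyl ester to (5R,6E)-2-methyl-5-(propan-2-yl)-5-[(triethylsilyl)oxy]-7-{[tri(propan-2-yl)silyl]oxy}hept-6-enoic acid F2. 1-Chloro-N,N,2-trimethylprop-1-en-1-amine converts it under neutral conditions into the corresponding acyl chloride, (5R,6E)-2-methyl-5-(propan-2-yl)-5-[(triethylsilyl)oxy]-7-{[tri(propan-2-yl)silyl]oxy}hept-6-enoyl chloride F3. Et3N at −20 °C dehydrochlorinates F3 to ketene 20; this preformed ketene solution is added to CH2=C(CH3)CH2MgCl at −78 °C (giving 21) and silylated with Me3SiCl as before, rejoining the route at 22.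

Step 4. What may go wrong: loss of the dimethyl acetal or of the silyl ether under the acidic chromium reagent, or oxidative cleavage of the enol ether double bond instead of ester formation. Fallback, setting out from 8: reductive cyanation of the ketone with p-toluenesulfonylmethyl isocyanide and KOtBu in DME–EtOH gives (5S)-7,7-dimethoxy-2-methyl-5-(propan-2-yl)-5-[(triethylsilyl)oxy]heptanenitrile F4. iBu2AlH at −78 °C and hydrolysis of the imine with aqueous tartrate buffer gives (5S)-7,7-dimethoxy-2-methyl-5-(propan-2-yl)-5-[(triethylsilyl)oxy]heptanal F5. Pinnick oxidation (NaClO2, NaH2PO4, 2-methylbut-2-ene, tBuOH–H2O) gives (5S)-7,7-dimethoxy-2-methyl-5-(propan-2-yl)-5-[(triethylsilyl)oxy]heptanoic acid F6, and Me3SiCHN2 in MeOH–toluene gives 12, where the route is rejoined.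

**Further compounds**

F1 | step 8 | (3R,3aS,4S,8aS)-4-hydroxy-6,8a-dimethyl-3-(propan-2-yl)-3-[(triethylsilyl)oxy]-2,3,3a,4,5,8a-hexahydroazulen-8(1H)-one | O[C@H]1CC(C)=CC(=O)[C@@]2(C)CC[C@@](O[Si](CC)(CC)CC)(C(C)C)[C@H]12
F2 | step 7 | (5R,6E)-2-methyl-5-(propan-2-yl)-5-[(triethylsilyl)oxy]-7-{[tri(propan-2-yl)silyl]oxy}hept-6-enoic acid (both C2 epimers) | OC(=O)C(C)CC[C@@](O[Si](CC)(CC)CC)(C(C)C)/C=C/O[Si](C(C)C)(C(C)C)C(C)C
F3 | step 7 | (5R,6E)-2-methyl-5-(propan-2-yl)-5-[(triethylsilyl)oxy]-7-{[tri(propan-2-yl)silyl]oxy}hept-6-enoyl chloride (both C2 epimers) | ClC(=O)C(C)CC[C@@](O[Si](CC)(CC)CC)(C(C)C)/C=C/O[Si](C(C)C)(C(C)C)C(C)C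
F4 | step 4 | (5S)-7,7-dimethoxy-2-methyl-5-(propan-2-yl)-5-[(triethylsilyl)oxy]heptanenitrile (both C2 epimers) | N#CC(C)CC[C@@](O[Si](CC)(CC)CC)(C(C)C)CC(OC)OC
F5 | step 4 | (5S)-7,7-dimethoxy-2-methyl-5-(propan-2-yl)-5-[(triethylsilyl)oxy]heptanal (both C2 epimers) | O=CC(C)CC[C@@](O[Si](CC)(CC)CC)(C(C)C)CC(OC)OC
F6 | step 4 | (5S)-7,7-dimethoxy-2-methyl-5-(propan-2-yl)-5-[(triethylsilyl)oxy]heptanoic acid (both C2 epimers) | OC(=O)C(C)CC[C@@](O[Si](CC)(CC)CC)(C(C)C)CC(OC)OC
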